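**Plan**

- Retrosynthesis: the allyl ester at C15, the two acyl groups and C13=C14 (olefination) are removed first. The C6/C7 dioxygenation is traced back to a 6-alkoxy-5,8-dien-7-one, and C1–C10 is then cut (ring A), which leaves an aromatic ring B. Last, C1–C2, C4–C5 and C9–C11 are cut.
- Enabling feature: ring B (C5 to C10) carries oxygen on adjacent C6 and C7, methyl on C8, the side chain on C9 and a methyl-bearing quaternary C10 para to the C7 oxygen. It is a catechol monoether that has been dearomatised by alkylation at C10.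
- Forward: ring B is bought as 4-bromo-3,5-dimethylphenol. The C9 chain is joined by B-alkyl Suzuki coupling, the C5 arm (C4 to C1) by prenylation, Claisen rearrangement and hydroformylation, and the C7 oxygen by ortho-lithiation. Ring A then closes by para-alkylation of the C7 phenoxide with the C1 iodide.
- Stereochemistry: C10 from the chiral ammonium ion pair in the ring A closure; C5 by α-face protonation next to the C6 ketone; C6 by α-face hydride addition; C7 by hydride delivery from the 6β-hydroxyl; 13E from the olefination.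

Key step: step 8

Remarks. Labdane numbering (C1 to C20) is used for all intermediates, the benzene ring of the early compounds being the later ring B. β is the face of ring B that carries the C10 methyl group, and ξ marks a centre carried as a mixture of epimers. The sense of face selection by the ammonium salt cannot be predicted, so the route is written for whichever of the pseudoenantiomeric cinchonine- and cinchonidine-derived salts favours the (10R)-dienone.

**Route**

Step 1
Reactants: 1 4-bromo-3,5-dimethylphenol; 2 2-methyl-2-vinyl-1,3-dioxolane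
Product: 4 3,5-dimethyl-4-[2-(2-methyl-1,3-dioxolan-2-yl)ethyl]phenol, via alkylborane 3 (not isolated)
Conditions: 2, 9-BBN, THF, 0 °C to rt; then 1, Pd(OAc)2 (3 mol%), SPhos (6 mol%), K3PO4 aq, THF, 65 °C
Reagents that add atoms: none
Why: B-alkyl Suzuki–Miyaura coupling, in which 9-BBN adds to the terminal carbon of the vinyl ketal and the primary alkyl group should then transfer to the hindered, electron-rich aryl bromide under a dialkylbiarylphosphine-ligated palladium catalyst, the ketal being inert.

Step 2
Reactants: 4 3,5-dimethyl-4-[2-(2-methyl-1,3-dioxolan-2-yl)ethyl]phenol; 5 1-bromo-3-methylbut-2-ene (prenyl bromide)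
Product: 6 2-{2-[2,6-dimethyl-4-(3-methylbut-2-enyloxy)phenyl]ethyl}-2-methyl-1,3-dioxolane
Conditions: K2CO3, acetone, reflux
Reagents that add atoms: none
Why: Williamson ether synthesis of the phenoxide with a reactive primary allylic bromide under mild carbonate conditions.

Step 3
Reactants: 6 2-{2-[2,6-dimethyl-4-(3-methylbut-2-enyloxy)phenyl]ethyl}-2-methyl-1,3-dioxolane
Product: 8 3,5-dimethyl-2-(2-methylbut-3-en-2-yl)-4-[2-(2-methyl-1,3-dioxolan-2-yl)ethyl]phenol, via ortho-dienone 7 (not isolated)
Conditions: PhNEt2, 190 °C, sealed tube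
Reagents that add atoms: none
Why: Aromatic Claisen rearrangement, a [3,3]-sigmatropic shift that delivers the dimethyl-substituted allyl terminus intramolecularly to the ortho carbon C5 (both ortho positions are equivalent and the para position is blocked), which should forge the congested C4–C5 bond that an intermolecular tert-alkylation could not, before tautomerisation restores the arene.

Step 4
Reactants: 8 3,5-dimethyl-2-(2-methylbut-3-en-2-yl)-4-[2-(2-methyl-1,3-dioxolan-2-yl)ethyl]phenol
Product: 9 2-{2-[4-(methoxymethoxy)-2,6-dimethyl-3-(2-methylbut-3-en-2-yl)phenyl]ethyl}-2-methyl-1,3-dioxolane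
Conditions: NaH, MOMCl, THF, 0 °C to rt
Reagents that add atoms: chloromethyl methyl ether COCCl
Why: O-alkylation of the hindered sodium phenoxide caps the C6 oxygen as a base-stable acetal, which later directs ortho-lithiation, blocks alkylation at O6 in the ring closure and also prevents acid-induced cyclisation of the phenol onto the alkene.

Step 5
Reactants: 9 2-{2-[4-(methoxymethoxy)-2,6-dimethyl-3-(2-methylbut-3-en-2-yl)phenyl]ethyl}-2-methyl-1,3-dioxolane
Product: 11 4-{6-(methoxymethoxy)-2,4-dimethyl-3-[2-(2-methyl-1,3-dioxolan-2-yl)ethyl]phenyl}-4-methylpentan-1-ol, via aldehyde 10 (not isolated)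
Conditions: Rh(acac)(CO)2 (1 mol%), Xantphos (2 mol%), CO/H2 (1:1, 20 bar), toluene, 80 °C; then NaBH4, MeOH, 0 °C
Reagents that add atoms: carbon monoxide [C-]#[O+]
Why: Rhodium-catalysed hydroformylation of the terminal alkene should place the formyl group on the terminal carbon because the neighbouring quaternary C4 disfavours branched insertion and rules out alkene isomerisation, and borohydride reduction in the same pot gives the primary alcohol at C1.

Step 6
Reactants: 11 4-{6-(methoxymethoxy)-2,4-dimethyl-3-[2-(2-methyl-1,3-dioxolan-2-yl)ethyl]phenyl}-4-methylpentan-1-ol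
Product: 14 3-(5-hydroxy-2-methylpentan-2-yl)-2-(methoxymethoxy)-4,6-dimethyl-5-[2-(2-methyl-1,3-dioxolan-2-yl)ethyl]phenol, via dilithio species 12 (not isolated), via arylboronate 13 (not isolated)
Conditions: s-BuLi (2.5 equiv), TMEDA, THF, −78 to −20 °C; B(OMe)3, −78 °C to rt; then H2O2, NaOH aq, 0 °C
Reagents that add atoms: hydrogen peroxide OO
Why: Directed ortho-metalation, in which (after deprotonation of the alcohol) the methoxymethoxy group guides lithiation to the only remaining ring C–H at C7, followed by borylation and peroxide oxidation of the arylboronate to the phenol.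

Step 7
Reactants: 14 3-(5-hydroxy-2-methylpentan-2-yl)-2-(methoxymethoxy)-4,6-dimethyl-5-[2-(2-methyl-1,3-dioxolan-2-yl)ethyl]phenol
Product: 15 3-(5-iodo-2-methylpentan-2-yl)-2-(methoxymethoxy)-4,6-dimethyl-5-[2-(2-methyl-1,3-dioxolan-2-yl)ethyl]phenol
Conditions: I2, PPh3, imidazole, CH2Cl2, 0 °C
Reagents that add atoms: iodine II
Why: Appel iodination converts only the primary aliphatic alcohol, since an aryloxyphosphonium ion cannot undergo substitution, so the hindered phenol stays free.

Step 8
Reactants: 15 3-(5-iodo-2-methylpentan-2-yl)-2-(methoxymethoxy)-4,6-dimethyl-5-[2-(2-methyl-1,3-dioxolan-2-yl)ethyl]phenol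
Product: 16 (10R)-13,13-ethylenedioxy-6-(methoxymethoxy)-14,15-dinorlabda-5,8-dien-7-one (10β-methyl)
Conditions: N-(9-anthracenylmethyl)-O-allylcinchoninium or -cinchonidinium bromide (10 mol%, the pseudoenantiomer that leads to (10R)-16), CsOH·H2O (solid), toluene (0.02 M), −20 °C
Reagents that add atoms: none
Why: Proposed new method: solid CsOH deprotonates the C7 phenol at the interface and the phenoxide enters toluene as a tight ion pair with the chiral ammonium cation, where its para carbon C10 displaces iodide from C1 in an intramolecular SN2 reaction that forms the C1–C10 bond and leaves the cross-conjugated 6-alkoxy-5,8-dien-7-one. The closest known reaction types are the base-mediated intramolecular para-alkylation of phenoxides to cyclohexadienones (Winstein–Masamune alkylation), established only without absolute stereocontrol, and asymmetric phase-transfer C-alkylation of enolates and naphtholates. Ring A closes in a 6-exo-tet mode, assisted by the gem-dimethyl group on C4. The only new stereocentre, C10, is to be set by the chiral cation, which sits at the phenoxide oxygen and must shield one face of the ring so that C1 bonds from the other. The step needs C- over O-alkylation and para over ortho attack: O7 cannot reach C1 without a strained meta-bridged ring, O6 is capped as its methoxymethyl ether, and the ortho carbon C6 bears that ether and lies beside the ion-paired cation, while attack at C10 gives the more stable cross-conjugated dienone. Rearomatisation is excluded because C10 carries a methyl group.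

Step 9
Reactants: 16 (10R)-13,13-ethylenedioxy-6-(methoxymethoxy)-14,15-dinorlabda-5,8-dien-7-one
Product: 17 (10R)-6-(methoxymethoxy)-14,15-dinorlabda-5,8-diene-7,13-dione
Conditions: PPTS, acetone/H2O (10:1), 50 °C
Reagents that add atoms: water O
Why: Acid-catalysed ketal hydrolysis under pyridinium catalysis, mild enough to spare the methoxymethyl ether, whose enol double bond is deactivated towards protonation by conjugation with the C7 carbonyl.

Step 10
Reactants: 17 (10R)-6-(methoxymethoxy)-14,15-dinorlabda-5,8-diene-7,13-dione; 18 allyl 2-(diethoxyphosphoryl)acetate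
Product: 19 allyl (10R,13E)-6-(methoxymethoxy)-7-oxolabda-5,8,13-trien-15-oate
Conditions: NaH, THF, 0 °C to rt
Reagents that add atoms: none
Why: Horner–Wadsworth–Emmons olefination of the unhindered methyl ketone, which should favour the E-trisubstituted enoate (the minor Z isomer to be removed by chromatography), while the hindered cross-conjugated C7 ketone does not react.

Step 11
Reactants: 19 allyl (10R,13E)-6-(methoxymethoxy)-7-oxolabda-5,8,13-trien-15-oate
Product: 21 allyl (13E)-7ξ-hydroxy-6-oxolabda-8,13-dien-15-oate (5α-H), via dienol 20 (not isolated)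
Conditions: NaBH4, CeCl3·7H2O, MeOH, −40 °C; then 1 M HCl aq, THF, 0 °C
Reagents that add atoms: water O
Why: Luche reduction adds hydride 1,2 to the dienone carbonyl, and mild aqueous acid then hydrolyses the now isolated enol ether with protonation at C5 from the α face, away from the C10 methyl group (the trans ring fusion is also expected to be the more stable one next to the C6 ketone), while the configuration at C7 is of no consequence because that centre is reoxidised in step 13.

Step 12
Reactants: 21 allyl (13E)-7ξ-hydroxy-6-oxolabda-8,13-dien-15-oate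
Product: 22 allyl (13E)-6β,7ξ-dihydroxylabda-8,13-dien-15-oate
Conditions: NaBH4, CeCl3·7H2O, MeOH, −40 to 0 °C
Reagents that add atoms: none
Why: Borohydride reduction of the hindered C6 ketone, in which hydride should approach from the α face because the β face is blocked by the syn-axial methyl groups on C4 and C10, which sets the axial 6β-hydroxyl group and leaves the conjugated ester untouched.

Step 13
Reactants: 22 allyl (13E)-6β,7ξ-dihydroxylabda-8,13-dien-15-oate
Product: 23 allyl (13E)-6β-hydroxy-7-oxolabda-8,13-dien-15-oate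
Conditions: MnO2, CH2Cl2, rt
Reagents that add atoms: none
Why: Chemoselective allylic oxidation by MnO2, which leaves the saturated and hindered 6β-hydroxyl alone and merges both C7 epimers into one enone.

Step 14
Reactants: 23 allyl (13E)-6β-hydroxy-7-oxolabda-8,13-dien-15-oate
Product: 24 allyl (13E)-6β,7α-dihydroxylabda-8,13-dien-15-oate
Conditions: Me4NBH(OAc)3, MeCN/AcOH (1:1), −20 °C
Reagents that add atoms: none
Why: Saksena–Evans hydroxyl-directed reduction, in which the 6β-hydroxyl exchanges onto boron and delivers hydride intramolecularly to the β face of the C7 carbonyl, which sets the 7α-hydroxyl group trans to the C6 oxygen.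

Step 15
Reactants: 24 allyl (13E)-6β,7α-dihydroxylabda-8,13-dien-15-oate
Product: 25 allyl (13E)-6β-hydroxy-7α-(3-methylbutanoyloxy)labda-8,13-dien-15-oate
Conditions: 3-methylbutanoyl chloride (1.1 equiv), pyridine, CH2Cl2, 0 °C
Reagents that add atoms: 3-methylbutanoyl chloride CC(C)CC(Cl)=O
Why: Selective acylation of the more accessible allylic 7α-hydroxyl, the axial 6β-hydroxyl being shielded by the syn-axial methyl groups on C4 and C10.

Step 16
Reactants: 25 allyl (13E)-6β-hydroxy-7α-(3-methylbutanoyloxy)labda-8,13-dien-15-oate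
Product: 26 allyl (13E)-6β-acetoxy-7α-(3-methylbutanoyloxy)labda-8,13-dien-15-oate
Conditions: Ac2O, DMAP, pyridine, 50 °C
Reagents that add atoms: acetic anhydride CC(=O)OC(C)=O
Why: DMAP-catalysed acetylation of the remaining hindered secondary alcohol under forcing conditions, with no acyl migration expected across the trans-diaxial diol.

Step 17
Reactants: 26 allyl (13E)-6β-acetoxy-7α-(3-methylbutanoyloxy)labda-8,13-dien-15-oate
Product: 27 (13E)-6β-acetoxy-7α-(3-methylbutanoyloxy)labda-8,13-dien-15-oic acid
Conditions: Pd(PPh3)4 (5 mol%), morpholine, THF, rt; dilute acid work-up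
Reagents that add atoms: none
Why: Tsuji–Trost deallylation, in which zerovalent palladium transfers the allyl group to morpholine and cleaves only the allyl ester, while the acetate and the hindered allylic ester at C7 on the tetrasubstituted alkene stay inert.

**Compound list**

1 | 4-bromo-3,5-dimethylphenol | Oc1cc(C)c(Br)c(C)c1 | starting material
2 | 2-methyl-2-vinyl-1,3-dioxolane | C=CC1(C)OCCO1 | starting material
3 | 9-[2-(2-methyl-1,3-dioxolan-2-yl)ethyl]-9-borabicyclo[3.3.1]nonane | CC1(CCB2C3CCCC2CCC3)OCCO1 | intermediate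
4 | 3,5-dimethyl-4-[2-(2-methyl-1,3-dioxolan-2-yl)ethyl]phenol | Oc1cc(C)c(CCC2(C)OCCO2)c(C)c1 | intermediate
5 | 1-bromo-3-methylbut-2-ene (prenyl bromide) | CC(C)=CCBr | starting material
6 | 2-{2-[2,6-dimethyl-4-(3-methylbut-2-enyloxy)phenyl]ethyl}-2-methyl-1,3-dioxolane | CC(C)=CCOc1cc(C)c(CCC2(C)OCCO2)c(C)c1 | intermediate
7 | 3,5-dimethyl-6-(2-methylbut-3-en-2-yl)-4-[2-(2-methyl-1,3-dioxolan-2-yl)ethyl]cyclohexa-2,4-dien-1-one (racemic) | O=C1C=C(C)C(CCC2(C)OCCO2)=C(C)C1C(C)(C)C=C | intermediate
8 | 3,5-dimethyl-2-(2-methylbut-3-en-2-yl)-4-[2-(2-methyl-1,3-dioxolan-2-yl)ethyl]phenol | Oc1cc(C)c(CCC2(C)OCCO2)c(C)c1C(C)(C)C=C | intermediate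
9 | 2-{2-[4-(methoxymethoxy)-2,6-dimethyl-3-(2-methylbut-3-en-2-yl)phenyl]ethyl}-2-methyl-1,3-dioxolane | COCOc1cc(C)c(CCC2(C)OCCO2)c(C)c1C(C)(C)C=C | intermediate
10 | 4-{6-(methoxymethoxy)-2,4-dimethyl-3-[2-(2-methyl-1,3-dioxolan-2-yl)ethyl]phenyl}-4-methylpentanal | COCOc1cc(C)c(CCC2(C)OCCO2)c(C)c1C(C)(C)CCC=O | intermediate
11 | 4-{6-(methoxymethoxy)-2,4-dimethyl-3-[2-(2-methyl-1,3-dioxolan-2-yl)ethyl]phenyl}-4-methylpentan-1-ol | COCOc1cc(C)c(CCC2(C)OCCO2)c(C)c1C(C)(C)CCCO | intermediate
12 | lithium alkoxide of 11 lithiated at C7 (dilithio species) | [Li]OCCCC(C)(C)c1c(OCOC)c([Li])c(C)c(CCC2(C)OCCO2)c1C | intermediate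
13 | dimethyl arylboronate at C7 (arm as lithium alkoxide) | [Li]OCCCC(C)(C)c1c(OCOC)c(B(OC)OC)c(C)c(CCC2(C)OCCO2)c1C | intermediate
14 | 3-(5-hydroxy-2-methylpentan-2-yl)-2-(methoxymethoxy)-4,6-dimethyl-5-[2-(2-methyl-1,3-dioxolan-2-yl)ethyl]phenol | Oc1c(C)c(CCC2(C)OCCO2)c(C)c(C(C)(C)CCCO)c1OCOC | intermediate
15 | 3-(5-iodo-2-methylpentan-2-yl)-2-(methoxymethoxy)-4,6-dimethyl-5-[2-(2-methyl-1,3-dioxolan-2-yl)ethyl]phenol | Oc1c(C)c(CCC2(C)OCCO2)c(C)c(C(C)(C)CCCI)c1OCOC | intermediate
16 | (10R)-13,13-ethylenedioxy-6-(methoxymethoxy)-14,15-dinorlabda-5,8-dien-7-one (10β-methyl) | O=C1C(C)=C(CCC3(C)OCCO3)[C@@]2(C)CCCC(C)(C)C2=C1OCOC | intermediate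
17 | (10R)-6-(methoxymethoxy)-14,15-dinorlabda-5,8-diene-7,13-dione | O=C1C(C)=C(CCC(C)=O)[C@@]2(C)CCCC(C)(C)C2=C1OCOC | intermediate
18 | allyl 2-(diethoxyphosphoryl)acetate | CCOP(=O)(OCC)CC(=O)OCC=C | starting material
19 | allyl (10R,13E)-6-(methoxymethoxy)-7-oxolabda-5,8,13-trien-15-oate | O=C1C(C)=C(CC/C(C)=C/C(=O)OCC=C)[C@@]2(C)CCCC(C)(C)C2=C1OCOC | intermediate
20 | allyl (13E)-7ξ-hydroxy-6-(methoxymethoxy)labda-5,8,13-trien-15-oate (10β-methyl; C7 epimers) | OC1C(C)=C(CC/C(C)=C/C(=O)OCC=C)[C@@]2(C)CCCC(C)(C)C2=C1OCOC | intermediate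
21 | allyl (13E)-7ξ-hydroxy-6-oxolabda-8,13-dien-15-oate (5α-H, 10β-methyl; C7 epimers) | O=C1C(O)C(C)=C(CC/C(C)=C/C(=O)OCC=C)[C@@]2(C)CCCC(C)(C)[C@H]12 | intermediate
22 | allyl (13E)-6β,7ξ-dihydroxylabda-8,13-dien-15-oate (5α-H, 10β-methyl; C7 epimers) | O[C@@H]1C(O)C(C)=C(CC/C(C)=C/C(=O)OCC=C)[C@@]2(C)CCCC(C)(C)[C@H]12 | intermediate
23 | allyl (13E)-6β-hydroxy-7-oxolabda-8,13-dien-15-oate (5α-H, 10β-methyl) | O[C@@H]1C(=O)C(C)=C(CC/C(C)=C/C(=O)OCC=C)[C@@]2(C)CCCC(C)(C)[C@H]12 | intermediate
24 | allyl (13E)-6β,7α-dihydroxylabda-8,13-dien-15-oate (5α-H, 10β-methyl) | O[C@@H]1[C@@H](O)C(C)=C(CC/C(C)=C/C(=O)OCC=C)[C@@]2(C)CCCC(C)(C)[C@H]12 | intermediate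
25 | allyl (13E)-6β-hydroxy-7α-(3-methylbutanoyloxy)labda-8,13-dien-15-oate | O[C@@H]1[C@@H](OC(=O)CC(C)C)C(C)=C(CC/C(C)=C/C(=O)OCC=C)[C@@]2(C)CCCC(C)(C)[C@H]12 | intermediate
26 | allyl (13E)-6β-acetoxy-7α-(3-methylbutanoyloxy)labda-8,13-dien-15-oate | CC(=O)O[C@@H]1[C@@H](OC(=O)CC(C)C)C(C)=C(CC/C(C)=C/C(=O)OCC=C)[C@@]2(C)CCCC(C)(C)[C@H]12 | intermediate
27 | (5S,6S,7S,10S,13E)-6β-acetoxy-7α-(3-methylbutanoyloxy)labda-8,13-dien-15-oic acid (5α-H, 10β-methyl) | CC(=O)O[C@@H]1[C@@H](OC(=O)CC(C)C)C(C)=C(CC/C(C)=C/C(=O)O)[C@@]2(C)CCCC(C)(C)[C@H]12 | target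

**Step count and risks**

Total steps: 17. Longest linear sequence: 17 steps (1 to 27); compounds 2, 5 and 18 enter as bought.

The three steps most likely to fail:

1. Step 8 (Proposed new method). The ion pair may discriminate the two faces of C10 poorly, or a background closure of unpaired cesium phenoxide may erode the enantiomeric purity. Fallback, setting out from 15: the iodide would be cyclised without chiral control under the classical conditions of this phenoxide alkylation (KOt-Bu, t-BuOH/THF, rt) to the racemic dienone F1. The enantiomers would then be separated by preparative chromatography on a chiral stationary phase (cellulose tris(3,5-dimethylphenylcarbamate), supercritical CO2/MeOH). The (10R)-enantiomer is compound 16, where the route is rejoined, and the (10S)-enantiomer F2 is set aside.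

2. Step 3. At 190 °C the prenyl ether may lose its allyl group as isoprene, the 1,1-dimethylallyl group may isomerise by the abnormal Claisen pathway, or the freed phenol may add to the alkene. Fallback, setting out from 4 and returning at 11, builds the C4–C5 bond by aryllithium addition and the C3–C4 bond by a radical reaction, which is much less sensitive to the flanking ortho groups than ionic substitution:
   - Phenol 4 would be protected (NaH, MOMCl, THF) as the methoxymethyl ether F3.
   - Lithiation ortho to the acetal (s-BuLi, TMEDA, THF, −78 °C) would give the aryllithium F4, and quenching with acetone would give the tertiary benzylic alcohol F5.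
   - Acylation with methyl chlorooxoacetate (Et3N, DMAP, CH2Cl2) would give the methyl oxalate F6, and saponification with one equivalent of CsOH (THF/H2O) the cesium oxalate F7.
   - Photoredox decarboxylation (Ir[dF(CF3)ppy]2(dtbbpy)PF6, blue light, DME/DMF, H2O) would release the tertiary radical at C4, which is trapped by methyl acrylate in a Giese addition to give the methyl ester F8.
   - Reduction with LiAlH4 (THF, 0 °C) would give alcohol 11.

3. Step 11. In acid, ionisation of the bis-allylic C7 alcohol to a cyclohexadienyl cation (followed by migration or loss of a proton) may compete with hydrolysis of the enol ether, and the ketol may transpose its carbonyl through the enediol. Fallback, setting out from 19 and returning at 22: the methoxymethyl group would be removed first (2 M HCl aq, THF, 40 °C), which gives the acid-stable diosphenol allyl (10R,13E)-6-hydroxy-7-oxolabda-5,8,13-trien-15-oate F9. An excess of NaBH4 with CeCl3·7H2O in MeOH would then reduce the C7 carbonyl; the resulting enediol would ketonise at C5 to ketol 21 in the flask, and this would be reduced on to diol 22, so that no acid meets the C7 alcohol.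

Further compounds
F1 | step 8 | racemic 13,13-ethylenedioxy-6-(methoxymethoxy)-14,15-dinorlabda-5,8-dien-7-one | O=C1C(C)=C(CCC3(C)OCCO3)C2(C)CCCC(C)(C)C2=C1OCOC
F2 | step 8 | (10S)-13,13-ethylenedioxy-6-(methoxymethoxy)-14,15-dinorlabda-5,8-dien-7-one | O=C1C(C)=C(CCC3(C)OCCO3)[C@]2(C)CCCC(C)(C)C2=C1OCOC
F3 | step 3 | 2-{2-[4-(methoxymethoxy)-2,6-dimethylphenyl]ethyl}-2-methyl-1,3-dioxolane | COCOc1cc(C)c(CCC2(C)OCCO2)c(C)c1
F4 | step 3 | aryllithium from F3, lithiated ortho to the methoxymethoxy group | COCOc1c([Li])c(C)c(CCC2(C)OCCO2)c(C)c1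
F5 | step 3 | 2-{6-(methoxymethoxy)-2,4-dimethyl-3-[2-(2-methyl-1,3-dioxolan-2-yl)ethyl]phenyl}propan-2-ol | COCOc1cc(C)c(CCC2(C)OCCO2)c(C)c1C(C)(C)O
F6 | step 3 | methyl oxalate of F5 | COCOc1cc(C)c(CCC2(C)OCCO2)c(C)c1C(C)(C)OC(=O)C(=O)OC
F7 | step 3 | cesium oxalate of F5 | COCOc1cc(C)c(CCC2(C)OCCO2)c(C)c1C(C)(C)OC(=O)C(=O)[O-].[Cs+]
F8 | step 3 | methyl 4-{6-(methoxymethoxy)-2,4-dimethyl-3-[2-(2-methyl-1,3-dioxolan-2-yl)ethyl]phenyl}-4-methylpentanoate | COCOc1cc(C)c(CCC2(C)OCCO2)c(C)c1C(C)(C)CCC(=O)OC
F9 | step 11 | allyl (10R,13E)-6-hydroxy-7-oxolabda-5,8,13-trien-15-oate | O=C1C(C)=C(CC/C(C)=C/C(=O)OCC=C)[C@@]2(C)CCCC(C)(C)C2=C1O
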